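**Retrosynthetic overview**

1. Atom labels follow germacrane numbering: ten-membered carbocycle C1–C10 (C14 on C10, C15 on C4) and lactone ring O–C6–C7–C11(=C13)–C12(=O). The C1/C10 oxirane comes last, from the 1(10)E olefin, and the C8 and C3 esters come from the free alcohols.
2. Key disconnection C7–C8. The unit C13=C11–C7–C8–O is a homoallylic alcohol whose allyl part lies in the lactone ring and whose C7–C8 bond lies only in the ten-membered ring. It maps back to an α-(bromomethyl)butenolide (C11=C7 endocyclic, C13–Br) tethered to a C8 aldehyde. A CrCl2 allylation with allyl transposition joins C7 and C8 (both electrophilic in the precursor), closes the carbocycle, sets C7 and C8 and unveils the exocyclic methylene in one operation.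
3. Acyclic precursor: the butenolide comes from Pd-catalysed carbonylative lactonisation of a (Z)-iodo allylic alcohol made from the C6 propargylic alcohol. C6 and C3 come from two zinc–ProPhenol alkynylations, the 4Z olefin from syn-carbocupration of an ynoate, and the 1(10)E olefin from Zr-catalysed carboalumination.
4. Ring order: butenolide (step 10), ten-membered carbocycle (step 15), oxirane (step 19).

Key step: step 15

Remark: the ProPhenol enantiomers in steps 3 and 8 assume that the (R,R)-ligand delivers the zinc acetylide to the Re face of the aldehyde (O > carbon substituent > H); if the sense is opposite the two ligands are exchanged, both being commercial.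

**Route**

Step 1
Reactants: 1 tert-butyl(but-3-yn-1-yloxy)dimethylsilane; 2 oxirane
Product: 5 (3E)-6-{[tert-butyl(dimethyl)silyl]oxy}-4-methylhex-3-en-1-ol, via alkenyldimethylalane 3 (not isolated), via lithium alkenylalanate 4 (not isolated)
Conditions: Me3Al, Cp2ZrCl2 (20 mol%), CH2Cl2, 0 °C to rt; evaporate, hexane; n-BuLi, −78 °C; 2, THF, −78 °C to rt; aq. NH4Cl
Reagents that add atoms: trimethylaluminium, C[Al](C)C
Why: Zirconium-catalysed Negishi carboalumination adds CH3 and Al syn across the terminal alkyne with the methyl (C14) on the internal carbon, which fixes the 1(10)E olefin, and the lithium alanate transfers the alkenyl group to oxirane with retention to add C2 and C3.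

Step 2
Reactants: 5 (3E)-6-{[tert-butyl(dimethyl)silyl]oxy}-4-methylhex-3-en-1-ol
Product: 6 (3E)-6-{[tert-butyl(dimethyl)silyl]oxy}-4-methylhex-3-enal
Conditions: Dess–Martin periodinane, NaHCO3, CH2Cl2, 0 °C; used crude
Reagents that add atoms: none
Why: Dess–Martin oxidation under bicarbonate buffer is neutral enough to give the β,γ-unsaturated aldehyde without migration of the C1=C10 double bond into conjugation.

Step 3
Reactants: 6 (3E)-6-{[tert-butyl(dimethyl)silyl]oxy}-4-methylhex-3-enal; 7 methyl prop-2-ynoate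
Product: 9 methyl (4S,6E)-9-{[tert-butyl(dimethyl)silyl]oxy}-4-hydroxy-7-methylnon-6-en-2-ynoate, via methylzinc acetylide 8 (not isolated)
Conditions: (R,R)-ProPhenol (20 mol%), Ph3PO (40 mol%), Me2Zn, toluene, 0 °C; 7 premixed, then 6 added slowly; aq. NH4Cl
Reagents that add atoms: none
Why: Zinc–ProPhenol catalysed enantioselective alkynylation, in which acetylide 8 and the aldehyde are held in the chiral dinuclear zinc pocket and the alkynyl group is delivered to the Re face, setting C3 as S.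

Step 4
Reactants: 9 methyl (4S,6E)-9-{[tert-butyl(dimethyl)silyl]oxy}-4-hydroxy-7-methylnon-6-en-2-ynoate
Product: 10 methyl (4S,6E)-4,9-bis{[tert-butyl(dimethyl)silyl]oxy}-7-methylnon-6-en-2-ynoate
Conditions: TBSCl, imidazole, DMF, 0 °C to rt
Reagents that add atoms: tert-butyldimethylsilyl chloride, CC(C)(C)[Si](C)(C)Cl
Why: Silyl ether formation blocks the C3 hydroxyl so that the (Z)-enoate formed next cannot lactonise and so that later only the C6 hydroxyl can direct hydride delivery.

Step 5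
Reactants: 10 methyl (4S,6E)-4,9-bis{[tert-butyl(dimethyl)silyl]oxy}-7-methylnon-6-en-2-ynoate
Product: 11 methyl (2Z,4S,6E)-4,9-bis{[tert-butyl(dimethyl)silyl]oxy}-3,7-dimethylnona-2,6-dienoate
Conditions: Me2CuLi (from MeLi and CuI), THF, −78 °C; MeOH then aq. NH4Cl at −78 °C
Reagents that add atoms: lithium dimethylcuprate, [Li+].C[Cu-]C
Why: Conjugate carbocupration of the ynoate is syn, and protonation of the alkenylcopper at −78 °C with retention places the new methyl (C15) cis to H-5 and hence C3 cis to C6, which is the 4Z geometry of the target.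

Step 6
Reactants: 11 methyl (2Z,4S,6E)-4,9-bis{[tert-butyl(dimethyl)silyl]oxy}-3,7-dimethylnona-2,6-dienoate
Product: 12 (2Z,4S,6E)-4,9-bis{[tert-butyl(dimethyl)silyl]oxy}-3,7-dimethylnona-2,6-dien-1-ol
Conditions: iBu2AlH, CH2Cl2, −78 °C; aq. KNaC4H4O6 (potassium sodium tartrate)
Reagents that add atoms: none
Why: 1,2-Reduction of the enoate with iBu2AlH at low temperature gives the (Z)-allylic alcohol without touching the silyl ethers or the olefin geometry.

Step 7
Reactants: 12 (2Z,4S,6E)-4,9-bis{[tert-butyl(dimethyl)silyl]oxy}-3,7-dimethylnona-2,6-dien-1-ol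
Product: 13 (2Z,4S,6E)-4,9-bis{[tert-butyl(dimethyl)silyl]oxy}-3,7-dimethylnona-2,6-dienal
Conditions: MnO2, CH2Cl2, rt
Reagents that add atoms: none
Why: Allylic oxidation with MnO2 is neutral and heterogeneous and should give the (Z)-enal without Z to E isomerisation, as in the oxidation of nerol to neral.

Step 8
Reactants: 13 (2Z,4S,6E)-4,9-bis{[tert-butyl(dimethyl)silyl]oxy}-3,7-dimethylnona-2,6-dienal; 14 triethyl(prop-2-yn-1-yloxy)silane
Product: 16 (4R,5Z,7S,9E)-7,12-bis{[tert-butyl(dimethyl)silyl]oxy}-6,10-dimethyl-1-[(triethylsilyl)oxy]dodeca-5,9-dien-2-yn-4-ol, via alkynyl(methyl)zinc 15 (not isolated)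
Conditions: (S,S)-ProPhenol (20 mol%), Ph3PO (40 mol%), Me2Zn, toluene, 0 °C; aq. NH4Cl
Reagents that add atoms: none
Why: Second zinc–ProPhenol alkynylation, here on an α,β-unsaturated aldehyde (the best substrate class), in which the enantiomeric dizinc catalyst delivers the acetylide to the Si face under catalyst control (the C3 centre is remote) and sets C6 as R.

Step 9
Reactants: 16 (4R,5Z,7S,9E)-7,12-bis{[tert-butyl(dimethyl)silyl]oxy}-6,10-dimethyl-1-[(triethylsilyl)oxy]dodeca-5,9-dien-2-yn-4-ol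
Product: 18 (2Z,4R,5Z,7S,9E)-7,12-bis{[tert-butyl(dimethyl)silyl]oxy}-2-iodo-6,10-dimethyl-1-[(triethylsilyl)oxy]dodeca-2,5,9-trien-4-ol, via cyclic vinylalanate 17 (not isolated)
Conditions: NaAlH2(OCH2CH2OMe)2, THF, 0 °C to rt; EtOAc; I2, THF, −78 °C
Reagents that add atoms: iodine, II
Why: Hydroxyl-directed trans-hydroalumination of the propargylic alkoxide delivers hydride to C7 and aluminium to C11 within a five-membered oxaluminole, and iododealumination with retention gives the (Z)-vinyl iodide with iodine cis to C6, as needed for lactonisation.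

Step 10
Reactants: 18 (2Z,4R,5Z,7S,9E)-7,12-bis{[tert-butyl(dimethyl)silyl]oxy}-2-iodo-6,10-dimethyl-1-[(triethylsilyl)oxy]dodeca-2,5,9-trien-4-ol
Product: 19 (5R)-5-[(1Z,3S,5E)-3,8-bis{[tert-butyl(dimethyl)silyl]oxy}-2,6-dimethylocta-1,5-dien-1-yl]-3-{[(triethylsilyl)oxy]methyl}furan-2(5H)-one
Conditions: Pd(PPh3)4 (5 mol%), CO (1 atm), K2CO3, THF, 40 °C
Reagents that add atoms: carbon monoxide, [C-]#[O+]
Why: Carbonylative lactonisation, in which zerovalent palladium inserts into the C–I bond, CO insertion gives an acylpalladium and the cis-disposed C6 hydroxyl captures it to close the butenolide, with K2CO3 as a base too weak and insoluble to epimerise the γ-position C6.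

Step 11
Reactants: 19 (5R)-5-[(1Z,3S,5E)-3,8-bis{[tert-butyl(dimethyl)silyl]oxy}-2,6-dimethylocta-1,5-dien-1-yl]-3-{[(triethylsilyl)oxy]methyl}furan-2(5H)-one
Product: 20 (5R)-5-[(1Z,3S,5E)-3,8-bis{[tert-butyl(dimethyl)silyl]oxy}-2,6-dimethylocta-1,5-dien-1-yl]-3-(hydroxymethyl)furan-2(5H)-one
Conditions: PPTS (cat.), MeOH/CH2Cl2, 0 °C
Reagents that add atoms: none
Why: Acid-catalysed methanolysis removes the primary allylic triethylsilyl ether far faster than the two tert-butyldimethylsilyl ethers (selective desilylation).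

Step 12
Reactants: 20 (5R)-5-[(1Z,3S,5E)-3,8-bis{[tert-butyl(dimethyl)silyl]oxy}-2,6-dimethylocta-1,5-dien-1-yl]-3-(hydroxymethyl)furan-2(5H)-one
Product: 21 (5R)-3-(bromomethyl)-5-[(1Z,3S,5E)-3,8-bis{[tert-butyl(dimethyl)silyl]oxy}-2,6-dimethylocta-1,5-dien-1-yl]furan-2(5H)-one
Conditions: CBr4, PPh3, CH2Cl2, 0 °C
Reagents that add atoms: carbon tetrabromide, BrC(Br)(Br)Br
Why: Appel bromination converts the primary allylic alcohol into the bromide by SN2 displacement under neutral conditions that leave the butenolide γ-centre and the silyl ethers untouched.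

Step 13
Reactants: 21 (5R)-3-(bromomethyl)-5-[(1Z,3S,5E)-3,8-bis{[tert-butyl(dimethyl)silyl]oxy}-2,6-dimethylocta-1,5-dien-1-yl]furan-2(5H)-one
Product: 22 (5R)-3-(bromomethyl)-5-[(1Z,3S,5E)-3-{[tert-butyl(dimethyl)silyl]oxy}-8-hydroxy-2,6-dimethylocta-1,5-dien-1-yl]furan-2(5H)-one
Conditions: CSA (cat.), MeOH/CH2Cl2, 0 °C
Reagents that add atoms: none
Why: Acid-catalysed methanolysis cleaves the unhindered primary silyl ether at C8 much faster than the hindered secondary allylic one at C3, and the amine-free medium spares the reactive allylic bromide (selective desilylation).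

Step 14
Reactants: 22 (5R)-3-(bromomethyl)-5-[(1Z,3S,5E)-3-{[tert-butyl(dimethyl)silyl]oxy}-8-hydroxy-2,6-dimethylocta-1,5-dien-1-yl]furan-2(5H)-one
Product: 23 (5R)-3-(bromomethyl)-5-[(1Z,3S,5E)-3-{[tert-butyl(dimethyl)silyl]oxy}-2,6-dimethyl-8-oxoocta-1,5-dien-1-yl]furan-2(5H)-one
Conditions: Dess–Martin periodinane, NaHCO3, CH2Cl2, 0 °C; used at once
Reagents that add atoms: none
Why: Buffered Dess–Martin oxidation gives the β,γ-unsaturated aldehyde under conditions that tolerate the allylic bromide, and the product is cyclised at once to avoid double-bond migration.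

Step 15
Reactants: 23 (5R)-3-(bromomethyl)-5-[(1Z,3S,5E)-3-{[tert-butyl(dimethyl)silyl]oxy}-2,6-dimethyl-8-oxoocta-1,5-dien-1-yl]furan-2(5H)-one
Product: 25 (1(10)E,3S,4Z,6R,7R,8S)-3-{[tert-butyl(dimethyl)silyl]oxy}-8-hydroxygermacra-1(10),4,11(13)-trien-12,6-olide, via allylchromium dichloride 24 (not isolated)
Conditions: CrCl2 (10 equiv), THF, rt, 23 added by syringe pump to 2 mM; aq. NH4Cl
Reagents that add atoms: none
Why: Two equivalents of CrCl2 reduce the allylic C13–Br bond to an η1-allyl complex of trivalent chromium 24, in which the normally electrophilic β-carbon C7 of the butenolide has become the nucleophilic γ-terminus, and this carbon adds to the electrophilic aldehyde carbon C8 through a six-membered Zimmerman–Traxler array (Cr–O=C8···C7=C11–C13) while the C7=C11 bond moves to the exocyclic C11=C13 position. The closest known reaction type is the Nozaki–Hiyama–Kishi carbonyl allylation with 2-(bromomethyl)acrylates and 3-(bromomethyl)butenolides, which is also known as an intramolecular closure of medium-ring carbocycles. The ten-membered ring C1–C10 closes by 10-exo-trig addition to the aldehyde (SE2′ at the allyl unit), and the five-membered lactone, already present, changes from butenolide to α-methylene-γ-butyrolactone. C8 is set by the chair transition state with C9 pseudo-equatorial: because the ring-locked allyl unit holds C6 trans to C13 (an E-crotyl type reagent), the anti relationship 7R,8S should result. C7 is set by the C6 stereocentre, the aldehyde adding to the butenolide face opposite the C5 alkenyl substituent, which gives the trans-fused lactone and should also be the less strained way to span the ring with the seven-atom tether. The step needs ring closure to beat intermolecular allylation, which high dilution and the two rigid olefins (1(10)E and 4Z) in the tether should secure, and it needs γ- over α-attack and tolerance of lactone, silyl ether and olefins, all of which are inherent to allylchromium reagents.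

Step 16
Reactants: 25 (1(10)E,3S,4Z,6R,7R,8S)-3-{[tert-butyl(dimethyl)silyl]oxy}-8-hydroxygermacra-1(10),4,11(13)-trien-12,6-olide
Product: 26 (1(10)E,3S,4Z,6R,7R,8S)-3-{[tert-butyl(dimethyl)silyl]oxy}-8-(3-methylbutanoyloxy)germacra-1(10),4,11(13)-trien-12,6-olide
Conditions: (iPrCH2CO)2O, Et3N, DMAP (cat.), CH2Cl2, 0 °C
Reagents that add atoms: 3-methylbutanoic anhydride, CC(C)CC(=O)OC(=O)CC(C)C
Why: DMAP-catalysed acylation of the secondary C8 hydroxyl is fast at 0 °C, which should outrun translactonisation of the C8 oxygen onto C12.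

Step 17
Reactants: 26 (1(10)E,3S,4Z,6R,7R,8S)-3-{[tert-butyl(dimethyl)silyl]oxy}-8-(3-methylbutanoyloxy)germacra-1(10),4,11(13)-trien-12,6-olide
Product: 27 (1(10)E,3S,4Z,6R,7R,8S)-3-hydroxy-8-(3-methylbutanoyloxy)germacra-1(10),4,11(13)-trien-12,6-olide
Conditions: HF·pyridine, THF, 0 °C to rt
Reagents that add atoms: none
Why: Fluoride-mediated desilylation under the mildly acidic HF·pyridine conditions frees the C3 hydroxyl without conjugate addition to the α-methylene lactone or ester cleavage.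

Step 18
Reactants: 27 (1(10)E,3S,4Z,6R,7R,8S)-3-hydroxy-8-(3-methylbutanoyloxy)germacra-1(10),4,11(13)-trien-12,6-olide
Product: 28 (1(10)E,3S,4Z,6R,7R,8S)-3-acetoxy-8-(3-methylbutanoyloxy)germacra-1(10),4,11(13)-trien-12,6-olide
Conditions: Ac2O, pyridine, DMAP (cat.), CH2Cl2, rt
Reagents that add atoms: acetic anhydride, CC(=O)OC(C)=O
Why: Standard acetylation of the secondary allylic C3 hydroxyl installs the acetate with retention, since the C–O bond is not touched.

Step 19
Reactants: 28 (1(10)E,3S,4Z,6R,7R,8S)-3-acetoxy-8-(3-methylbutanoyloxy)germacra-1(10),4,11(13)-trien-12,6-olide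
Product: 29 (1R,3S,4Z,6R,7R,8S,10R)-3-acetoxy-1,10-epoxy-8-(3-methylbutanoyloxy)germacra-4,11(13)-dien-12,6-olide (CNP0157657.1)
Conditions: mCPBA, NaHCO3, CH2Cl2, 0 °C
Reagents that add atoms: 3-chloroperoxybenzoic acid, OOC(=O)c1cccc(Cl)c1
Why: Prilezhaev epoxidation is stereospecific (the E olefin gives the trans oxirane), should select the electron-rich isolated C1=C10 bond over C4=C5 (deactivated by two allylic acyloxy groups) and the conjugated C11=C13 bond, and is expected to attack the exposed outer face of the ten-membered ring to set 1R,10R.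

**Compound list**

1 | tert-butyl(but-3-yn-1-yloxy)dimethylsilane | C#CCCO[Si](C)(C)C(C)(C)C | starting material
2 | oxirane | C1CO1 | starting material
3 | [(1E)-4-{[tert-butyl(dimethyl)silyl]oxy}-2-methylbut-1-en-1-yl]dimethylaluminium | C[Al](C)/C=C(\C)CCO[Si](C)(C)C(C)(C)C | intermediate
4 | lithium butyl[(1E)-4-{[tert-butyl(dimethyl)silyl]oxy}-2-methylbut-1-en-1-yl]dimethylaluminate | [Li+].CCCC[Al-](C)(C)/C=C(\C)CCO[Si](C)(C)C(C)(C)C | intermediate
5 | (3E)-6-{[tert-butyl(dimethyl)silyl]oxy}-4-methylhex-3-en-1-ol | OCC/C=C(\C)CCO[Si](C)(C)C(C)(C)C | intermediate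
6 | (3E)-6-{[tert-butyl(dimethyl)silyl]oxy}-4-methylhex-3-enal | O=CC/C=C(\C)CCO[Si](C)(C)C(C)(C)C | intermediate
7 | methyl prop-2-ynoate | C#CC(=O)OC | starting material
8 | methyl 3-(methylzincio)prop-2-ynoate | COC(=O)C#C[Zn]C | intermediate
9 | methyl (4S,6E)-9-{[tert-butyl(dimethyl)silyl]oxy}-4-hydroxy-7-methylnon-6-en-2-ynoate | COC(=O)C#C[C@@H](O)C/C=C(\C)CCO[Si](C)(C)C(C)(C)C | intermediate
10 | methyl (4S,6E)-4,9-bis{[tert-butyl(dimethyl)silyl]oxy}-7-methylnon-6-en-2-ynoate | COC(=O)C#C[C@@H](O[Si](C)(C)C(C)(C)C)C/C=C(\C)CCO[Si](C)(C)C(C)(C)C | intermediate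
11 | methyl (2Z,4S,6E)-4,9-bis{[tert-butyl(dimethyl)silyl]oxy}-3,7-dimethylnona-2,6-dienoate | COC(=O)/C=C(/C)[C@@H](O[Si](C)(C)C(C)(C)C)C/C=C(\C)CCO[Si](C)(C)C(C)(C)C | intermediate
12 | (2Z,4S,6E)-4,9-bis{[tert-butyl(dimethyl)silyl]oxy}-3,7-dimethylnona-2,6-dien-1-ol | OC/C=C(/C)[C@@H](O[Si](C)(C)C(C)(C)C)C/C=C(\C)CCO[Si](C)(C)C(C)(C)C | intermediate
13 | (2Z,4S,6E)-4,9-bis{[tert-butyl(dimethyl)silyl]oxy}-3,7-dimethylnona-2,6-dienal | O=C/C=C(/C)[C@@H](O[Si](C)(C)C(C)(C)C)C/C=C(\C)CCO[Si](C)(C)C(C)(C)C | intermediate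
14 | triethyl(prop-2-yn-1-yloxy)silane | C#CCO[Si](CC)(CC)CC | starting material
15 | methyl{3-[(triethylsilyl)oxy]prop-1-yn-1-yl}zinc | C[Zn]C#CCO[Si](CC)(CC)CC | intermediate
16 | (4R,5Z,7S,9E)-7,12-bis{[tert-butyl(dimethyl)silyl]oxy}-6,10-dimethyl-1-[(triethylsilyl)oxy]dodeca-5,9-dien-2-yn-4-ol | CC[Si](CC)(CC)OCC#C[C@H](O)/C=C(/C)[C@@H](O[Si](C)(C)C(C)(C)C)C/C=C(\C)CCO[Si](C)(C)C(C)(C)C | intermediate
17 | sodium (5R)-5-[(1Z,3S,5E)-3,8-bis{[tert-butyl(dimethyl)silyl]oxy}-2,6-dimethylocta-1,5-dien-1-yl]-2,2-bis(2-methoxyethoxy)-3-{[(triethylsilyl)oxy]methyl}-2,5-dihydro-1,2-oxaluminol-2-uide | [Na+].COCCO[Al-]1(OCCOC)O[C@H](/C=C(/C)[C@@H](O[Si](C)(C)C(C)(C)C)C/C=C(\C)CCO[Si](C)(C)C(C)(C)C)C=C1CO[Si](CC)(CC)CC | intermediate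
18 | (2Z,4R,5Z,7S,9E)-7,12-bis{[tert-butyl(dimethyl)silyl]oxy}-2-iodo-6,10-dimethyl-1-[(triethylsilyl)oxy]dodeca-2,5,9-trien-4-ol | CC[Si](CC)(CC)OC/C(I)=C/[C@H](O)/C=C(/C)[C@@H](O[Si](C)(C)C(C)(C)C)C/C=C(\C)CCO[Si](C)(C)C(C)(C)C | intermediate
19 | (5R)-5-[(1Z,3S,5E)-3,8-bis{[tert-butyl(dimethyl)silyl]oxy}-2,6-dimethylocta-1,5-dien-1-yl]-3-{[(triethylsilyl)oxy]methyl}furan-2(5H)-one | CC[Si](CC)(CC)OCC1=C[C@@H](/C=C(/C)[C@@H](O[Si](C)(C)C(C)(C)C)C/C=C(\C)CCO[Si](C)(C)C(C)(C)C)OC1=O | intermediate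
20 | (5R)-5-[(1Z,3S,5E)-3,8-bis{[tert-butyl(dimethyl)silyl]oxy}-2,6-dimethylocta-1,5-dien-1-yl]-3-(hydroxymethyl)furan-2(5H)-one | OCC1=C[C@@H](/C=C(/C)[C@@H](O[Si](C)(C)C(C)(C)C)C/C=C(\C)CCO[Si](C)(C)C(C)(C)C)OC1=O | intermediate
21 | (5R)-3-(bromomethyl)-5-[(1Z,3S,5E)-3,8-bis{[tert-butyl(dimethyl)silyl]oxy}-2,6-dimethylocta-1,5-dien-1-yl]furan-2(5H)-one | BrCC1=C[C@@H](/C=C(/C)[C@@H](O[Si](C)(C)C(C)(C)C)C/C=C(\C)CCO[Si](C)(C)C(C)(C)C)OC1=O | intermediate
22 | (5R)-3-(bromomethyl)-5-[(1Z,3S,5E)-3-{[tert-butyl(dimethyl)silyl]oxy}-8-hydroxy-2,6-dimethylocta-1,5-dien-1-yl]furan-2(5H)-one | BrCC1=C[C@@H](/C=C(/C)[C@@H](O[Si](C)(C)C(C)(C)C)C/C=C(\C)CCO)OC1=O | intermediate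
23 | (5R)-3-(bromomethyl)-5-[(1Z,3S,5E)-3-{[tert-butyl(dimethyl)silyl]oxy}-2,6-dimethyl-8-oxoocta-1,5-dien-1-yl]furan-2(5H)-one | BrCC1=C[C@@H](/C=C(/C)[C@@H](O[Si](C)(C)C(C)(C)C)C/C=C(\C)CC=O)OC1=O | intermediate
24 | dichloro({(5R)-5-[(1Z,3S,5E)-3-{[tert-butyl(dimethyl)silyl]oxy}-2,6-dimethyl-8-oxoocta-1,5-dien-1-yl]-2-oxo-2,5-dihydrofuran-3-yl}methyl)chromium | Cl[Cr](Cl)CC1=C[C@@H](/C=C(/C)[C@@H](O[Si](C)(C)C(C)(C)C)C/C=C(\C)CC=O)OC1=O | intermediate
25 | (1(10)E,3S,4Z,6R,7R,8S)-3-{[tert-butyl(dimethyl)silyl]oxy}-8-hydroxygermacra-1(10),4,11(13)-trien-12,6-olide | C=C1C(=O)O[C@@H]2/C=C(/C)[C@@H](O[Si](C)(C)C(C)(C)C)C/C=C(\C)C[C@H](O)[C@@H]12 | intermediate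
26 | (1(10)E,3S,4Z,6R,7R,8S)-3-{[tert-butyl(dimethyl)silyl]oxy}-8-(3-methylbutanoyloxy)germacra-1(10),4,11(13)-trien-12,6-olide | C=C1C(=O)O[C@@H]2/C=C(/C)[C@@H](O[Si](C)(C)C(C)(C)C)C/C=C(\C)C[C@H](OC(=O)CC(C)C)[C@@H]12 | intermediate
27 | (1(10)E,3S,4Z,6R,7R,8S)-3-hydroxy-8-(3-methylbutanoyloxy)germacra-1(10),4,11(13)-trien-12,6-olide | C=C1C(=O)O[C@@H]2/C=C(/C)[C@@H](O)C/C=C(\C)C[C@H](OC(=O)CC(C)C)[C@@H]12 | intermediate
28 | (1(10)E,3S,4Z,6R,7R,8S)-3-acetoxy-8-(3-methylbutanoyloxy)germacra-1(10),4,11(13)-trien-12,6-olide | C=C1C(=O)O[C@@H]2/C=C(/C)[C@@H](OC(C)=O)C/C=C(\C)C[C@H](OC(=O)CC(C)C)[C@@H]12 | intermediate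
29 | (1R,3S,4Z,6R,7R,8S,10R)-3-acetoxy-1,10-epoxy-8-(3-methylbutanoyloxy)germacra-4,11(13)-dien-12,6-olide (CNP0157657.1) | C=C1C(=O)O[C@@H]2/C=C(/C)[C@@H](OC(C)=O)C[C@H]3O[C@]3(C)C[C@H](OC(=O)CC(C)C)[C@@H]12 | target

**Step count and risks**

Total steps: 19. Longest linear sequence: 19 steps (1 to 29); 2, 7 and 14 are purchased building blocks that enter this one sequence.

Steps most likely to fail:

1. Step 15. What may go wrong: the ten-membered closure may leave the chair-like array, so that the aldehyde face is not differentiated (wrong sense at C8), and intermolecular allylation may compete. The fallback sets out from 23 and returns at 26. If the CrCl2 closure of 23 delivers mainly the C8 epimer, (1(10)E,3S,4Z,6R,7R,8R)-3-{[tert-butyl(dimethyl)silyl]oxy}-8-hydroxygermacra-1(10),4,11(13)-trien-12,6-olide F1, the centre is corrected by substitution instead of by transition-state control. Mitsunobu esterification of F1 with 3-methylbutanoic acid (PPh3, diisopropyl azodicarboxylate, toluene, 0 °C) should invert C8 and install the ester at once, giving 26 and replacing step 16.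

2. Step 19. What may go wrong: peracid attack on the wrong face of the C1=C10 olefin, since the ring conformer exposes only one face, or competing attack at C4=C5. The fallback sets out from 28 and returns at 29, and puts the oxygen on the face opposite to the one a direct oxidant reaches. N-Bromosuccinimide in aqueous 1,2-dimethoxyethane at 0 °C should form the bromonium ion on the exposed face, and water should open it anti at the tertiary carbon C10 to give (1S,3S,4Z,6R,7R,8S,10R)-3-acetoxy-1-bromo-10-hydroxy-8-(3-methylbutanoyloxy)germacra-4,11(13)-dien-12,6-olide F2. K2CO3 in acetone at rt then closes the oxirane by SN2 displacement at C1 with inversion, giving 29.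

3. Step 3. What may go wrong: erosion of enantioselectivity, and double-bond migration or self-condensation of the enolisable β,γ-unsaturated aldehyde during the slow zinc-mediated addition. The fallback sets out from 6 and returns at 9, and sets the stereocentre by reduction instead of addition. The lithium acetylide of 7 (LiN(SiMe3)2, THF, −78 °C) should add rapidly to 6 to give racemic methyl (6E)-9-{[tert-butyl(dimethyl)silyl]oxy}-4-hydroxy-7-methylnon-6-en-2-ynoate F3. Buffered Dess–Martin oxidation gives the ynone methyl (6E)-9-{[tert-butyl(dimethyl)silyl]oxy}-7-methyl-4-oxonon-6-en-2-ynoate F4. Midland reduction with (S)-Alpine-Borane (B-isopinocampheyl-9-borabicyclo[3.3.1]nonane from (−)-α-pinene, THF, rt) should then give 9.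

**Further compounds**

F1 | step 15 | (1(10)E,3S,4Z,6R,7R,8R)-3-{[tert-butyl(dimethyl)silyl]oxy}-8-hydroxygermacra-1(10),4,11(13)-trien-12,6-olide | C=C1C(=O)O[C@@H]2/C=C(/C)[C@@H](O[Si](C)(C)C(C)(C)C)C/C=C(\C)C[C@@H](O)[C@@H]12
F2 | step 19 | (1S,3S,4Z,6R,7R,8S,10R)-3-acetoxy-1-bromo-10-hydroxy-8-(3-methylbutanoyloxy)germacra-4,11(13)-dien-12,6-olide | C=C1C(=O)O[C@@H]2/C=C(/C)[C@@H](OC(C)=O)C[C@H](Br)[C@@](O)(C)C[C@H](OC(=O)CC(C)C)[C@@H]12
F3 | step 3 | methyl (6E)-9-{[tert-butyl(dimethyl)silyl]oxy}-4-hydroxy-7-methylnon-6-en-2-ynoate (racemic) | COC(=O)C#CC(O)C/C=C(\C)CCO[Si](C)(C)C(C)(C)C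
F4 | step 3 | methyl (6E)-9-{[tert-butyl(dimethyl)silyl]oxy}-7-methyl-4-oxonon-6-en-2-ynoate | COC(=O)C#CC(=O)C/C=C(\C)CCO[Si](C)(C)C(C)(C)C
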